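**Plan**

- Retrosynthetic cuts: (a) the two C–C bonds that fuse the cyclopentene ring of the cyclopenta[b]chromenone onto the oxa-bridged core (chromone C2–CH and C(OH)(CO2Me)–CH); (b) the two bridgehead–arene bonds of the resulting 1-aryl-1,4-epoxy-1,4-dihydronaphthalene (aryne + 2-arylfuran); (c) the pyrone ring (enaminone route).
- Enabling feature: the cyclopentene sits cis and exo on the C2–C3 edge of a 7-oxabicyclo[2.2.1]heptene, i.e. on a strained alkene, and the chromone C2–H bond lies beside a ketone on C3 that can direct a metal to C2 and then accept the alkyl–metal bond formed by insertion.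
- Forward order: chromone keto ester 14 (steps 1–5); bromophenol 22 and furylresorcinol 25 are tied through a diisopropylsilylene (step 10), which makes the aryne–furan Diels–Alder reaction intramolecular and fixes its orientation (step 11, benzo-fused oxa-bridged bicycle); step 13 closes the cyclopentene ring between chromone and bicycle; step 14 removes acetates and silylene.
- Stereochemistry: the two bridgeheads form together as a racemate in step 11 and are resolved by a lipase in step 12; the two ring-fusion CH centres and the carbinol centre are set in step 13 relative to them (exo, cis insertion; carbonyl addition with the ester on the convex face).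
- Helpers: the silylene (tether in step 11, conformational lock in step 13, protecting group) and the aryl acetate (handle for the enzyme) leave in step 14.

Key step: step 13

Remark: species that exist only bound to the catalyst in step 13 are described in its Why line and carry no number; the racemic compounds 31 and 32 are drawn as the enantiomer that is carried on.
Assumption: a lipase is available for step 12 that cleaves the aryl acetate of the unwanted enantiomer faster; the sense has to be fixed by screening, and if every lipase screened showed the opposite sense the phenol would be the wanted half and would be re-acetylated.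

**Route**

Step 1
Reactants: 1 3,5-dihydroxybenzyl alcohol; 2 chloromethyl methyl ether
Product: 3 1,3-bis(methoxymethoxy)-5-[(methoxymethoxy)methyl]benzene
Conditions: 2 (3.6 equiv), iPr2NEt, CH2Cl2, 0 °C to rt
Reagents that add atoms: chloromethyl methyl ether, COCCl
Why: O-alkylation of both phenols and the benzylic alcohol with the chloromethyl ether should give the tris(methoxymethyl) ether, whose two aryl acetal groups direct the next metalation.

Step 2
Reactants: 3 1,3-bis(methoxymethoxy)-5-[(methoxymethoxy)methyl]benzene; 4 N-methoxy-N-methylacetamide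
Product: 7 1-{2,6-bis(methoxymethoxy)-4-[(methoxymethoxy)methyl]phenyl}ethan-1-one, via aryllithium 5 (not isolated), via lithium hemiaminal 6 (not isolated)
Conditions: n-BuLi, THF, 0 °C; then 4, −78 °C to rt; then H2O
Reagents that add atoms: N-methoxy-N-methylacetamide, CC(=O)N(C)OC
Why: Directed ortho-metalation should occur at the position flanked by both methoxymethoxy groups, and acylation with the Weinreb amide stops at the chelated tetrahedral adduct, so the methyl ketone forms without over-addition.

Step 3
Reactants: 7 1-{2,6-bis(methoxymethoxy)-4-[(methoxymethoxy)methyl]phenyl}ethan-1-one; 8 N,N-dimethylformamide dimethyl acetal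
Product: 9 (E)-3-(dimethylamino)-1-{2,6-bis(methoxymethoxy)-4-[(methoxymethoxy)methyl]phenyl}prop-2-en-1-one
Conditions: 8 (neat), 100 °C
Reagents that add atoms: N,N-dimethylformamide dimethyl acetal, COC(OC)N(C)C
Why: Condensation of the methyl ketone with the amide acetal (enaminone formation) should give the E enaminone with loss of methanol.

Step 4
Reactants: 9 (E)-3-(dimethylamino)-1-{2,6-bis(methoxymethoxy)-4-[(methoxymethoxy)methyl]phenyl}prop-2-en-1-one; 10 methyl chlorooxoacetate
Product: 12 methyl 2-[5-hydroxy-7-(hydroxymethyl)-4-oxo-4H-chromen-3-yl]-2-oxoacetate, via acyl enaminone 11 (not isolated)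
Conditions: 10, pyridine, CH2Cl2, 0 °C; then CF3CO2H/CH2Cl2 (1:1, wet), rt; aq. NaHCO3 work-up
Reagents that add atoms: methyl chlorooxoacetate, COC(=O)C(=O)Cl
Why: The enaminone α-carbon is C-acylated by the oxalyl chloride, and acid removal of the three acetals lets a freed phenol add to the enamine carbon and expel dimethylamine (enaminone route to 3-acylchromones).

Step 5
Reactants: 12 methyl 2-[5-hydroxy-7-(hydroxymethyl)-4-oxo-4H-chromen-3-yl]-2-oxoacetate; 13 acetic anhydride
Product: 14 methyl 2-[5-acetoxy-7-(acetoxymethyl)-4-oxo-4H-chromen-3-yl]-2-oxoacetate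
Conditions: Ac2O, pyridine, DMAP (cat.), CH2Cl2, 0 °C to rt
Reagents that add atoms: acetic anhydride, CC(=O)OC(C)=O
Why: DMAP-catalysed acetylation caps the primary alcohol and the chelated 5-OH, which would otherwise bind the cobalt catalyst of step 13 as an O,O-chelate with the chromone carbonyl.

Step 6
Reactants: 15 4-hydroxy-3-methylbenzaldehyde; 16 4-bromo-2-methylbutan-2-ol
Product: 17 4-(3-hydroxy-3-methylbutoxy)-3-methylbenzaldehyde
Conditions: K2CO3, KI (cat.), DMF, 70 °C
Reagents that add atoms: 4-bromo-2-methylbutan-2-ol, CC(C)(O)CCBr
Why: Williamson ether synthesis of the phenoxide with the primary bromide; the tertiary alcohol does not compete.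

Step 7
Reactants: 17 4-(3-hydroxy-3-methylbutoxy)-3-methylbenzaldehyde; 18 3-chloroperoxybenzoic acid
Product: 20 4-(3-hydroxy-3-methylbutoxy)-3-methylphenol, via aryl formate 19 (not isolated)
Conditions: mCPBA, CH2Cl2, rt; then K2CO3 (cat.), MeOH, 0 °C
Reagents that add atoms: 3-chloroperoxybenzoic acid, OOC(=O)c1cccc(Cl)c1
Why: Baeyer–Villiger (Dakin-type) oxidation with migration of the electron-rich aryl group gives the formate, which methanol cleaves to the phenol that becomes the free benzo-ring OH of the target.

Step 8
Reactants: 20 4-(3-hydroxy-3-methylbutoxy)-3-methylphenol; 21 N-bromosuccinimide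
Product: 22 2-bromo-4-(3-hydroxy-3-methylbutoxy)-5-methylphenol
Conditions: NBS, CH2Cl2, −20 to 0 °C
Reagents that add atoms: N-bromosuccinimide, O=C1CCC(=O)N1Br
Why: Electrophilic bromination ortho to the free hydroxyl should take the unhindered position para to the methyl group, which leaves one C–H bond flanked by bromine and the ether oxygen.

Step 9
Reactants: 23 2-bromobenzene-1,3-diol; 24 2-(furan-2-yl)-4,4,5,5-tetramethyl-1,3,2-dioxaborolane
Product: 25 2-(furan-2-yl)benzene-1,3-diol
Conditions: Pd(OAc)2 (2 mol%), 2-dicyclohexylphosphino-2',6'-dimethoxybiphenyl (4 mol%), K3PO4, dioxane/H2O, 60 °C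
Reagents that add atoms: 2-(furan-2-yl)-4,4,5,5-tetramethyl-1,3,2-dioxaborolane, CC1(C)OB(c2ccco2)OC1(C)C
Why: Suzuki–Miyaura coupling; the bulky electron-rich biaryl phosphine allows oxidative addition to the doubly ortho-substituted bromide and a coupling fast enough to outrun protodeboronation of the furyl boronate.

Step 10
Reactants: 22 2-bromo-4-(3-hydroxy-3-methylbutoxy)-5-methylphenol; 26 dichlorodiisopropylsilane; 25 2-(furan-2-yl)benzene-1,3-diol
Product: 28 [2-bromo-4-(3-hydroxy-3-methylbutoxy)-5-methylphenoxy][2-(furan-2-yl)-3-hydroxyphenoxy]diisopropylsilane, via chlorosilane 27 (not isolated)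
Conditions: 26 (3 equiv), Et3N, CH2Cl2, −78 to 0 °C; excess 26 removed in vacuo; then 25 (3 equiv), imidazole, CH2Cl2/DMF, 0 °C to rt
Reagents that add atoms: dichlorodiisopropylsilane, CC(C)[Si](Cl)(Cl)C(C)C
Why: Stepwise silyl ether formation: the second chloride of the hindered dichlorosilane is displaced much more slowly than the first, so the monochlorosilane can be made with excess silane and then joined to an excess of the symmetric diol (mono-silylation); only phenols react, the tertiary alcohol does not.

Step 11
Reactants: 28 [2-bromo-4-(3-hydroxy-3-methylbutoxy)-5-methylphenoxy][2-(furan-2-yl)-3-hydroxyphenoxy]diisopropylsilane; 13 acetic anhydride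
Product: 32 racemic silylene-bridged 1-aryl-1,4-epoxy-1,4-dihydronaphthalene diacetate (2-acetoxy-6-oxyphenyl at C1; 3-acetoxy-3-methylbutoxy at C5; methyl at C6; the C8 oxygen and the aryl oxygen joined by Si(iPr)2), via lithiated bromoarene 29 (not isolated), via aryne 30 (not isolated), via dilithium cycloadduct 31 (not isolated)
Conditions: lithium 2,2,6,6-tetramethylpiperidide (3.5 equiv), THF (0.01 M), −78 to −20 °C; then Ac2O (6 equiv), −20 °C to rt
Reagents that add atoms: acetic anhydride, CC(=O)OC(C)=O
Why: Deprotonation of the C–H bond between bromine and the ether oxygen and loss of LiBr give the aryne, which undergoes an intramolecular Diels–Alder reaction with the tethered furan; the two-oxygen silicon tether lets only the aryne carbon next to the silyloxy group reach the aryl-bearing furan carbon (eight-membered dioxasilocine ring), both bridgehead centres form together as a racemate, and the phenoxide and tertiary alkoxide are acetylated in the quench.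

Step 12
Reactants: 32 racemic silylene-bridged 1-aryl-1,4-epoxy-1,4-dihydronaphthalene diacetate
Product: 33 silylene-bridged 1-aryl-1,4-epoxy-1,4-dihydronaphthalene diacetate as the single enantiomer with the bridgehead configuration of the target (unreacted enantiomer)
Conditions: immobilised lipase (from a commercial panel, the one that leaves 33 unreacted), phosphate buffer (pH 7)/t-BuOMe, 30 °C, to about 55% conversion
Reagents that add atoms: none
Why: Kinetic resolution by a lipase (serine carboxylic-ester hydrolase): the aryl acetate lies ortho to the carbon that carries the stereogenic bridgehead, so the enzyme should hydrolyse one enantiomer faster, the tertiary acetate is not a lipase substrate, and running past half conversion leaves the wanted enantiomer enantiopure.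

Step 13
Reactants: 14 methyl 2-[5-acetoxy-7-(acetoxymethyl)-4-oxo-4H-chromen-3-yl]-2-oxoacetate; 33 silylene-bridged 1-aryl-1,4-epoxy-1,4-dihydronaphthalene diacetate (single enantiomer)
Product: 34 hexacyclic adduct: the target skeleton with acetates on the chromone 5-oxygen, the 7-CH2O group and one resorcinol oxygen, and with the other resorcinol oxygen and the benzo-ring oxygen joined by Si(iPr)2
Conditions: [(C5Me5)Co(MeCN)3](SbF6)2 (10 mol%), NaO2CCMe3 (30 mol%), ClCH2CH2Cl, 50 °C
Reagents that add atoms: none
Why: Proposed new method: pivalate-assisted metalation of the chromone C2–H bond, directed by the ketone oxygen of the keto ester on C3, should give a five-membered cobaltacycle of trivalent cobalt, the strained alkene of 33 should insert into its Co–C2 bond, and the new C(sp3)–Co bond should add to the still coordinated ketone before pivalic acid frees the tertiary alcohol and the catalyst. The closest known reaction type is the redox-neutral [3+2] annulation by C–H activation, alkene or alkyne insertion and addition of the resulting carbon–metal bond to the directing carbonyl (aryl ketones with alkynes to indenols; aromatic and vinylic amides with oxa-bridged bicyclic alkenes), not yet shown for a chromone C2–H bond with a keto ester as director and acceptor. The first C–C bond is made intermolecularly and the cyclopentene ring is then closed by a 5-exo-trig addition of the alkylcobalt carbon to the C=O group. The two ring-fusion CH centres are set cis by the suprafacial insertion and exo by the shape of the bicycle (the face syn to the oxygen bridge is the open one), hence relative to the resolved bridgeheads of 33; the carbinol centre is set in the carbonyl addition, in which the ester should take the convex side next to the ring-fusion hydrogens and the cobalt-bound oxygen the side of the oxygen bridge, which can also hold the metal. The step needs the chromone carbon, not cobalt, at the alkene carbon beside the aryl-bearing bridgehead: the silylene ring turns that aryl group face-on to the exo side, where the flat O1 edge of the chromone can lie over it but the C5Me5 cap of cobalt cannot. It also needs capture of the alkylcobalt before β-oxygen elimination opens the bridge, for which the very electrophilic ketone held in a seven-membered chelate and the silver-free, buffered catalyst are chosen, while the acetoxy group on C5 leaves the chromone carbonyl no peri C–H bond to activate.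

Step 14
Reactants: 34 hexacyclic adduct
Product: 35 aspergichromone B
Conditions: K2CO3 (0.5 equiv), MeOH, 0 °C to rt; aq. NH4Cl
Reagents that add atoms: none
Why: Base-catalysed methanolysis (transesterification) should cleave the two aryl acetates, the primary acetate and both aryloxy–silicon bonds, while the hindered tertiary acetate reacts far more slowly and the methyl ester is only exchanged with methanol; no stereocentre is touched.

**Compound list**

1 | 3,5-dihydroxybenzyl alcohol | OCc1cc(O)cc(O)c1 | starting material
2 | chloromethyl methyl ether | COCCl | starting material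
3 | 1,3-bis(methoxymethoxy)-5-[(methoxymethoxy)methyl]benzene | COCOCc1cc(OCOC)cc(OCOC)c1 | intermediate
4 | N-methoxy-N-methylacetamide | CC(=O)N(C)OC | starting material
5 | 2,6-bis(methoxymethoxy)-4-[(methoxymethoxy)methyl]phenyllithium | [Li]c1c(OCOC)cc(COCOC)cc1OCOC | intermediate
6 | lithium hemiaminal (tetrahedral adduct of 5 and 4) | CC(O[Li])(N(C)OC)c1c(OCOC)cc(COCOC)cc1OCOC | intermediate
7 | 1-{2,6-bis(methoxymethoxy)-4-[(methoxymethoxy)methyl]phenyl}ethan-1-one | CC(=O)c1c(OCOC)cc(COCOC)cc1OCOC | intermediate
8 | N,N-dimethylformamide dimethyl acetal | COC(OC)N(C)C | starting material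
9 | (E)-3-(dimethylamino)-1-{2,6-bis(methoxymethoxy)-4-[(methoxymethoxy)methyl]phenyl}prop-2-en-1-one | CN(C)/C=C/C(=O)c1c(OCOC)cc(COCOC)cc1OCOC | intermediate
10 | methyl chlorooxoacetate | COC(=O)C(=O)Cl | starting material
11 | methyl 3-{2,6-bis(methoxymethoxy)-4-[(methoxymethoxy)methyl]benzoyl}-4-(dimethylamino)-2-oxobut-3-enoate | COC(=O)C(=O)C(=CN(C)C)C(=O)c1c(OCOC)cc(COCOC)cc1OCOC | intermediate
12 | methyl 2-[5-hydroxy-7-(hydroxymethyl)-4-oxo-4H-chromen-3-yl]-2-oxoacetate | COC(=O)C(=O)c1coc2cc(CO)cc(O)c2c1=O | intermediate
13 | acetic anhydride | CC(=O)OC(C)=O | starting material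
14 | methyl 2-[5-acetoxy-7-(acetoxymethyl)-4-oxo-4H-chromen-3-yl]-2-oxoacetate | COC(=O)C(=O)c1coc2cc(COC(C)=O)cc(OC(C)=O)c2c1=O | intermediate
15 | 4-hydroxy-3-methylbenzaldehyde | Cc1cc(C=O)ccc1O | starting material
16 | 4-bromo-2-methylbutan-2-ol | CC(C)(O)CCBr | starting material
17 | 4-(3-hydroxy-3-methylbutoxy)-3-methylbenzaldehyde | Cc1cc(C=O)ccc1OCCC(C)(C)O | intermediate
18 | 3-chloroperoxybenzoic acid | OOC(=O)c1cccc(Cl)c1 | starting material
19 | 4-(3-hydroxy-3-methylbutoxy)-3-methylphenyl formate | Cc1cc(OC=O)ccc1OCCC(C)(C)O | intermediate
20 | 4-(3-hydroxy-3-methylbutoxy)-3-methylphenol | Cc1cc(O)ccc1OCCC(C)(C)O | intermediate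
21 | N-bromosuccinimide | O=C1CCC(=O)N1Br | starting material
22 | 2-bromo-4-(3-hydroxy-3-methylbutoxy)-5-methylphenol | Cc1cc(O)c(Br)cc1OCCC(C)(C)O | intermediate
23 | 2-bromobenzene-1,3-diol | Oc1cccc(O)c1Br | starting material
24 | 2-(furan-2-yl)-4,4,5,5-tetramethyl-1,3,2-dioxaborolane | CC1(C)OB(c2ccco2)OC1(C)C | starting material
25 | 2-(furan-2-yl)benzene-1,3-diol | Oc1cccc(O)c1-c1ccco1 | intermediate
26 | dichlorodiisopropylsilane | CC(C)[Si](Cl)(Cl)C(C)C | starting material
27 | chloro[2-bromo-4-(3-hydroxy-3-methylbutoxy)-5-methylphenoxy]diisopropylsilane | CC(C)[Si](Cl)(Oc1cc(C)c(OCCC(C)(C)O)cc1Br)C(C)C | intermediate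
28 | [2-bromo-4-(3-hydroxy-3-methylbutoxy)-5-methylphenoxy][2-(furan-2-yl)-3-hydroxyphenoxy]diisopropylsilane | CC(C)[Si](Oc1cc(C)c(OCCC(C)(C)O)cc1Br)(Oc1cccc(O)c1-c1ccco1)C(C)C | intermediate
29 | trilithio derivative of 28 (lithium phenoxide, lithium tert-alkoxide, aryllithium between Br and the ether oxygen) | CC(C)[Si](Oc1cc(C)c(OCCC(C)(C)O[Li])c([Li])c1Br)(Oc1cccc(O[Li])c1-c1ccco1)C(C)C | intermediate
30 | aryne (dilithium salt) formed from 29 by loss of LiBr | CC(C)[Si](OC1=CC(C)=C(OCCC(C)(C)O[Li])C#C1)(Oc1cccc(O[Li])c1-c1ccco1)C(C)C | intermediate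
31 | racemic dilithium salt of the intramolecular aryne–furan cycloadduct | C1=C[C@H]2O[C@]1(c1c(O[Li])cccc1O[Si](C(C)C)(C(C)C)O3)c1c3cc(C)c(OCCC(C)(C)O[Li])c12 | intermediate
32 | racemic silylene-bridged 1-aryl-1,4-epoxy-1,4-dihydronaphthalene diacetate (relative configuration as drawn) | C1=C[C@H]2O[C@]1(c1c(OC(C)=O)cccc1O[Si](C(C)C)(C(C)C)O3)c1c3cc(C)c(OCCC(C)(C)OC(C)=O)c12 | intermediate
33 | the same diacetate as the single enantiomer drawn (bridgehead configuration of the target) | C1=C[C@H]2O[C@]1(c1c(OC(C)=O)cccc1O[Si](C(C)C)(C(C)C)O3)c1c3cc(C)c(OCCC(C)(C)OC(C)=O)c12 | intermediate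
34 | hexacyclic adduct (tri-O-acetyl, O,O-diisopropylsilylene derivative of the target; cyclopentene exo and cis on the oxa-bridged ring, tertiary OH on the side of the oxygen bridge) | COC(=O)[C@@]1(O)c2c(oc3cc(COC(C)=O)cc(OC(C)=O)c3c2=O)[C@H]2[C@@H]1[C@H]1O[C@]2(c2c(OC(C)=O)cccc2O[Si](C(C)C)(C(C)C)O4)c2c4cc(C)c(OCCC(C)(C)OC(C)=O)c21 | intermediate
35 | aspergichromone B | COC(=O)[C@@]1(O)c2c(oc3cc(CO)cc(O)c3c2=O)[C@H]2[C@@H]1[C@H]1O[C@]2(c2c(O)cccc2O)c2c(O)cc(C)c(OCCC(C)(C)OC(C)=O)c21 | target

**Count and risks**

Total step count: 14. Longest linear sequence: 8 steps (6, 7, 8, 10, 11, 12, 13, 14).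

Steps most likely to fail:

Step 13 (bears the label). What may go wrong: metalation of the chromone C2–H bond may be outrun by reversible carboxylate addition to the electron-poor pyrone. The alkylcobalt may undergo β-oxygen elimination, opening the bridge and aromatising to a naphthalene, before it reaches the ketone. Insertion may occur with the reverse orientation relative to the aryl-bearing bridgehead. The fallback uses known chemistry, sets out from 14 and comes back at 34. Compound 14 is zincated at C2 with 2,2,6,6-tetramethylpiperidylzinc chloride–lithium chloride, (C9H18N)ZnCl·LiCl, in THF at 25 °C to give the 2-chlorozincio chromone keto ester F1. Iodolysis with I2 gives the 2-iodochromone keto ester F2. F2 and 33 with CoI2(Ph2PCH2CH2PPh2) (5 mol%) and Zn powder in MeCN at 80 °C should give 34. This is the reductive [3+2] carbocyclisation known for ortho-iodoaryl ketones with alkynes and alkenes: oxidative addition of the C–I bond to low-valent cobalt, exo carbocobaltation of the strained alkene, addition of the alkylcobalt to the ketone, and turnover by zinc. It needs no C–H metalation and no free carboxylate.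

Step 11. What may go wrong: the aryne may be captured by the lithium tert-alkoxide of the side chain (seven-membered ether) or by the amide base instead of the tethered furan, or the alkoxide may attack silicon and scramble the tether before the cycloaddition. The fallback drops the intramolecular mode, sets out from 22 and 25 and comes back at 32. Both are fully silylated (Et3SiOTf, 2,6-lutidine) to the bis(triethylsilyl) ether of the bromophenol F3 and 2-[2,6-bis(triethylsilyloxy)phenyl]furan F4. F3 with lithium 2,2,6,6-tetramethylpiperidide in THF gives the protected aryne F5, which is trapped by excess F4 in an intermolecular Diels–Alder reaction; the two regioisomeric adducts are separated and the wanted one is the racemic tetrakis(triethylsilyl) cycloadduct F6. Bu4NF/AcOH frees the racemic tetraol F7. Dichlorodiisopropylsilane and imidazole at high dilution bridge the only two phenols that can share a ring, giving the racemic silylene diol F8. Ac2O, Et3N and DMAP then give 32.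

Step 12. What may go wrong: the lipase may discriminate poorly between the enantiomers, or may not turn over the hindered aryl acetate at all. The fallback sets out from 32 and comes back at 33: racemic 32 is resolved by preparative chromatography on a chiral stationary phase (cellulose tris(3,5-dimethylphenylcarbamate)), which makes no new compound (F0).

**Further compounds**

F1 | step 13 | [5-acetoxy-7-(acetoxymethyl)-3-(2-methoxy-2-oxoacetyl)-4-oxo-4H-chromen-2-yl]zinc chloride | COC(=O)C(=O)c1c([Zn]Cl)oc2cc(COC(C)=O)cc(OC(C)=O)c2c1=O
F2 | step 13 | methyl 2-[5-acetoxy-7-(acetoxymethyl)-2-iodo-4-oxo-4H-chromen-3-yl]-2-oxoacetate | COC(=O)C(=O)c1c(I)oc2cc(COC(C)=O)cc(OC(C)=O)c2c1=O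
F3 | step 11 | [2-bromo-5-methyl-4-(3-methyl-3-triethylsilyloxybutoxy)phenoxy]triethylsilane | CC[Si](CC)(CC)Oc1cc(C)c(OCCC(C)(C)O[Si](CC)(CC)CC)cc1Br
F4 | step 11 | 2-[2,6-bis(triethylsilyloxy)phenyl]furan | CC[Si](CC)(CC)Oc1cccc(O[Si](CC)(CC)CC)c1-c1ccco1
F5 | step 11 | 4-methyl-3-(3-methyl-3-triethylsilyloxybutoxy)-6-(triethylsilyloxy)benzyne | CC[Si](CC)(CC)OC1=CC(C)=C(OCCC(C)(C)O[Si](CC)(CC)CC)C#C1
F6 | step 11 | racemic tetrakis(triethylsilyl) ether of the 1-aryl-1,4-epoxy-1,4-dihydronaphthalene | C1=C[C@H]2O[C@]1(c1c(O[Si](CC)(CC)CC)cccc1O[Si](CC)(CC)CC)c1c(O[Si](CC)(CC)CC)cc(C)c(OCCC(C)(C)O[Si](CC)(CC)CC)c12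
F7 | step 11 | racemic 1-(2,6-dihydroxyphenyl)-5-(3-hydroxy-3-methylbutoxy)-6-methyl-1,4-epoxy-1,4-dihydronaphthalen-8-ol | C1=C[C@H]2O[C@]1(c1c(O)cccc1O)c1c(O)cc(C)c(OCCC(C)(C)O)c12
F8 | step 11 | racemic silylene-bridged diol (free phenol and free tertiary alcohol) | C1=C[C@H]2O[C@]1(c1c(O)cccc1O[Si](C(C)C)(C(C)C)O3)c1c3cc(C)c(OCCC(C)(C)O)c12
F0 | step 12 | none | none
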